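**Retrosynthetic overview**
1. Target 20 ⇒ epoxy ketone 13: break the C6–O bond of the senecioate. In the forward direction this C–O bond is made last by nitrone acylation and a [3,3] shift, which sets C6.
2. 13 ⇒ enone 10: the oxirane C–O bonds come from a hydroxyl-directed epoxidation of the cis allylic alcohol (reduce, epoxidise, re-oxidise).
3. 10 ⇒ enal 3: the side chain comes from asymmetric allylboration (sets C8), acetylation and cross-metathesis with 2-methylbut-2-ene.
4. 3 ⇒ (R)-carvone 1 by allylic oxidation of the isopropenyl methyl group.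
5. Ring order: the cyclohexane ring is taken intact from carvone; the oxirane is the only ring formed (step 6).

Assumption: locants follow carvone (C1 carbonyl, C2 methyl-bearing carbon, C3, C4, C5 side-chain carbon, C6; side chain C7(=CH2), C8 carbinol), and a one-pot sequence without isolation counts as one step.

**Step 1**
Reactants: 1 (R)-(−)-carvone
Product: 3 2-[(1R)-4-methyl-5-oxocyclohex-3-en-1-yl]prop-2-enal, via 10-hydroxycarvone 2 (not isolated)
Conditions: SeO2 (0.3 equiv), t-BuOOH (3 equiv), CH2Cl2, rt; then MnO2 (excess), rt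
Reagents that add atoms: tert-butyl hydroperoxide, CC(C)(C)OO; selenium dioxide, O=[Se]=O
Why: Riley allylic oxidation (ene reaction, then [2,3]-sigmatropic shift) attacks the methyl group of the electron-rich 1,1-disubstituted alkene and not the electron-poor enone, and MnO2 then oxidises only the allylic alcohol, so C5 is untouched.

**Step 2**
Reactants: 3 2-[(1R)-4-methyl-5-oxocyclohex-3-en-1-yl]prop-2-enal; 4 (+)-B-allyldiisopinocampheylborane (antipode from (−)-α-pinene)
Product: 6 (5R)-5-[(3R)-3-hydroxyhexa-1,5-dien-2-yl]-2-methylcyclohex-2-en-1-one, via diisopinocampheylborinate ester 5 (not isolated)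
Conditions: 4 (1.1 equiv, 1 M in pentane), Et2O, −78 °C; then HOCH2CH2NH2, rt
Reagents that add atoms: (+)-B-allyldiisopinocampheylborane 4, C=CCB([C@H]1C[C@H]2C[C@@H]([C@@H]1C)C2(C)C)[C@H]1C[C@H]2C[C@@H]([C@@H]1C)C2(C)C
Why: Brown allylboration through a closed chair transition state is reagent-controlled and aldehyde-selective at −78 °C; this antipode adds allyl to the Re face of the aldehyde (as it does with benzaldehyde to give the R alcohol), which sets C8 as R, and the amine work-up avoids alkaline peroxide that would epoxidise the enone.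

**Step 3**
Reactants: 6 (5R)-5-[(3R)-3-hydroxyhexa-1,5-dien-2-yl]-2-methylcyclohex-2-en-1-one; 7 acetic anhydride
Product: 8 (3R)-2-[(1R)-4-methyl-5-oxocyclohex-3-en-1-yl]hexa-1,5-dien-3-yl acetate
Conditions: Ac2O, pyridine, DMAP (cat.), CH2Cl2, 0 °C → rt
Reagents that add atoms: acetic anhydride 7, CC(=O)OC(C)=O
Why: DMAP-catalysed O-acylation of the secondary alcohol occurs with retention at C8 and masks the only hydroxyl that could later misdirect the vanadium epoxidation.

**Step 4**
Reactants: 8 (3R)-2-[(1R)-4-methyl-5-oxocyclohex-3-en-1-yl]hexa-1,5-dien-3-yl acetate; 9 2-methylbut-2-ene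
Product: 10 (3R)-6-methyl-2-[(1R)-4-methyl-5-oxocyclohex-3-en-1-yl]hepta-1,5-dien-3-yl acetate
Conditions: second-generation Grubbs catalyst RuCl2(=CHPh)(H2IMes)(PCy3) (5 mol %), 9 (excess), CH2Cl2, 35 °C
Reagents that add atoms: 2-methylbut-2-ene 9, CC=C(C)C
Why: Olefin cross-metathesis exchanges the terminal CH2 for an isopropylidene group, and only the monosubstituted alkene reacts because the 1,1-disubstituted alkene and the ring enone are too hindered or electron-poor to enter the catalytic cycle.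

**Step 5**
Reactants: 10 (3R)-6-methyl-2-[(1R)-4-methyl-5-oxocyclohex-3-en-1-yl]hepta-1,5-dien-3-yl acetate
Product: 11 (3R)-2-[(1R,5R)-5-hydroxy-4-methylcyclohex-3-en-1-yl]-6-methylhepta-1,5-dien-3-yl acetate
Conditions: NaBH4, CeCl3·7H2O, MeOH, −78 → −40 °C
Reagents that add atoms: none
Why: Luche 1,2-reduction delivers hydride axially to the half-chair with the C5 substituent equatorial, as in carvone to cis-carveol, and gives the temporary C1 alcohol cis to the side chain while the acetate survives.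

**Step 6**
Reactants: 11 (3R)-2-[(1R,5R)-5-hydroxy-4-methylcyclohex-3-en-1-yl]-6-methylhepta-1,5-dien-3-yl acetate
Product: 12 (3R)-2-[(1S,3S,5R,6R)-5-hydroxy-6-methyl-7-oxabicyclo[4.1.0]heptan-3-yl]-6-methylhepta-1,5-dien-3-yl acetate
Conditions: VO(acac)2 (3 mol %), t-BuOOH (1.3 equiv), CH2Cl2, 0 °C → rt
Reagents that add atoms: tert-butyl hydroperoxide, CC(C)(C)OO
Why: Hydroxyl-directed epoxidation through a vanadium alkoxide peroxo complex delivers oxygen to the ring alkene on the face of the C1 hydroxyl, which sets both oxirane carbons cis to the side chain (the face that nucleophilic enone epoxidation does not give), and the side-chain alkenes, which have no free allylic hydroxyl, react far more slowly.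

**Step 7**
Reactants: 12 (3R)-2-[(1S,3S,5R,6R)-5-hydroxy-6-methyl-7-oxabicyclo[4.1.0]heptan-3-yl]-6-methylhepta-1,5-dien-3-yl acetate
Product: 13 (3R)-6-methyl-2-[(1S,3R,6S)-6-methyl-5-oxo-7-oxabicyclo[4.1.0]heptan-3-yl]hepta-1,5-dien-3-yl acetate
Conditions: Dess–Martin periodinane, pyridine, CH2Cl2, 0 °C → rt
Reagents that add atoms: none
Why: Buffered Dess–Martin oxidation converts the secondary alcohol to the ketone without touching the oxirane, the acetate or the alkenes, and removes the temporary C1 stereocentre.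

**Step 8**
Reactants: 13 (3R)-6-methyl-2-[(1S,3R,6S)-6-methyl-5-oxo-7-oxabicyclo[4.1.0]heptan-3-yl]hepta-1,5-dien-3-yl acetate; 14 N-methylhydroxylamine hydrochloride; 15 3-methylbut-2-enoyl chloride
Product: 20 (1S,3S,4S,6S)-4-[(3R)-3-acetoxy-6-methylhepta-1,5-dien-2-yl]-1-methyl-2-oxo-7-oxabicyclo[4.1.0]heptan-3-yl 3-methylbut-2-enoate (CNP0168401.1), via N-methyl nitrone 16 (not isolated), via N-acyloxyiminium chloride 17 (not isolated), via N-acyloxy enamine 18 (not isolated), via alpha-acyloxy N-methylimine 19 (not isolated)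
Conditions: MeNHOH·HCl, NaHCO3, 4 Å MS, CH2Cl2, rt; then 15, −78 °C; Et3N, −78 → 0 °C; then aq. citric acid, THF, rt
Reagents that add atoms: 3-methylbut-2-enoyl chloride 15, CC(C)=CC(=O)Cl; N-methylhydroxylamine hydrochloride 14, CNO.Cl; water, O
Why: Proposed new method: a one-pot ketone to alpha-acyloxy ketone conversion in which the ketone is condensed to its N-methyl nitrone, the nitrone oxygen is acylated by the enoyl chloride at −78 °C (before any base is present, so no vinylketene deconjugation), and Et3N then removes a C6 proton (C2 is quaternary, so only one enamine can form) to give an N-acyloxy enamine whose weak N–O bond drives a concerted chair [3,3]-sigmatropic shift that joins the former acyl carbonyl oxygen to C6 on the face opposite both the C5 side chain and the oxirane, while the nitrone oxygen becomes the ester carbonyl oxygen and hydrolysis of the imine returns the ketone; the trans-diequatorial product is also expected to be the thermodynamic one, so imine–enamine equilibration can only reinforce it; the closest known reactions are the acylation–rearrangement of isolated nitrones of simple cycloalkanones with saturated or aromatic acyl chlorides and the alpha-oxyacylation of ketones with N-alkyl-O-acylhydroxylamines, neither shown in one pot on an alpha,beta-epoxy ketone, with an alpha,beta-unsaturated acyl chloride, or with 1,2-stereoinduction.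

**Compound list**
1 | (R)-(−)-carvone, (5R)-2-methyl-5-(prop-1-en-2-yl)cyclohex-2-en-1-one | C=C(C)[C@@H]1CC=C(C)C(=O)C1 | starting material
2 | 10-hydroxycarvone, (5R)-5-(3-hydroxyprop-1-en-2-yl)-2-methylcyclohex-2-en-1-one | C=C(CO)[C@@H]1CC=C(C)C(=O)C1 | intermediate
3 | 2-[(1R)-4-methyl-5-oxocyclohex-3-en-1-yl]prop-2-enal | C=C(C=O)[C@@H]1CC=C(C)C(=O)C1 | intermediate
4 | (+)-B-allyldiisopinocampheylborane | C=CCB([C@H]1C[C@H]2C[C@@H]([C@@H]1C)C2(C)C)[C@H]1C[C@H]2C[C@@H]([C@@H]1C)C2(C)C | starting material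
5 | (3R)-2-[(1R)-4-methyl-5-oxocyclohex-3-en-1-yl]hexa-1,5-dien-3-yl diisopinocampheylborinate | C=C([C@@H](CC=C)OB([C@H]1C[C@H]2C[C@@H]([C@@H]1C)C2(C)C)[C@H]1C[C@H]2C[C@@H]([C@@H]1C)C2(C)C)[C@@H]1CC=C(C)C(=O)C1 | intermediate
6 | (5R)-5-[(3R)-3-hydroxyhexa-1,5-dien-2-yl]-2-methylcyclohex-2-en-1-one | C=C([C@@H](CC=C)O)[C@@H]1CC=C(C)C(=O)C1 | intermediate
7 | acetic anhydride | CC(=O)OC(C)=O | starting material
8 | (3R)-2-[(1R)-4-methyl-5-oxocyclohex-3-en-1-yl]hexa-1,5-dien-3-yl acetate | C=C([C@@H](CC=C)OC(C)=O)[C@@H]1CC=C(C)C(=O)C1 | intermediate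
9 | 2-methylbut-2-ene | CC=C(C)C | starting material
10 | (3R)-6-methyl-2-[(1R)-4-methyl-5-oxocyclohex-3-en-1-yl]hepta-1,5-dien-3-yl acetate | C=C([C@@H](CC=C(C)C)OC(C)=O)[C@@H]1CC=C(C)C(=O)C1 | intermediate
11 | (3R)-2-[(1R,5R)-5-hydroxy-4-methylcyclohex-3-en-1-yl]-6-methylhepta-1,5-dien-3-yl acetate (OH cis to the side chain) | C=C([C@@H](CC=C(C)C)OC(C)=O)[C@@H]1CC=C(C)[C@H](O)C1 | intermediate
12 | (3R)-2-[(1S,3S,5R,6R)-5-hydroxy-6-methyl-7-oxabicyclo[4.1.0]heptan-3-yl]-6-methylhepta-1,5-dien-3-yl acetate (oxirane, OH and side chain all cis) | C=C([C@@H](CC=C(C)C)OC(C)=O)[C@@H]1C[C@@H]2O[C@]2(C)[C@H](O)C1 | intermediate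
13 | (3R)-6-methyl-2-[(1S,3R,6S)-6-methyl-5-oxo-7-oxabicyclo[4.1.0]heptan-3-yl]hepta-1,5-dien-3-yl acetate (oxirane cis to the side chain) | C=C([C@@H](CC=C(C)C)OC(C)=O)[C@@H]1C[C@@H]2O[C@]2(C)C(=O)C1 | intermediate
14 | N-methylhydroxylamine hydrochloride | CNO.Cl | starting material
15 | 3-methylbut-2-enoyl chloride (senecioyl chloride) | CC(C)=CC(=O)Cl | starting material
16 | N-methyl nitrone of 13 (C=N(+)(CH3)O(−) in place of the ring C=O; C=N geometry not fixed) | C=C([C@@H](CC=C(C)C)OC(C)=O)[C@@H]1C[C@@H]2O[C@]2(C)C(=[N+](C)[O-])C1 | intermediate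
17 | N-methyl-N-(3-methylbut-2-enoyloxy)iminium chloride of 13 (C=N geometry not fixed) | C=C([C@@H](CC=C(C)C)OC(C)=O)[C@@H]1C[C@@H]2O[C@]2(C)C(=[N+](C)OC(=O)C=C(C)C)C1.[Cl-] | intermediate
18 | N-methyl-N-(3-methylbut-2-enoyloxy) enamine of 13 (C1=C6 double bond) | C=C([C@@H](CC=C(C)C)OC(C)=O)[C@@H]1C[C@@H]2O[C@]2(C)C(N(C)OC(=O)C=C(C)C)=C1 | intermediate
19 | N-methylimine of 20 (C=NCH3 in place of the ring C=O) | C=C([C@@H](CC=C(C)C)OC(C)=O)[C@@H]1C[C@@H]2O[C@]2(C)C(=NC)[C@H]1OC(=O)C=C(C)C | intermediate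
20 | (1S,3S,4S,6S)-4-[(3R)-3-acetoxy-6-methylhepta-1,5-dien-2-yl]-1-methyl-2-oxo-7-oxabicyclo[4.1.0]heptan-3-yl 3-methylbut-2-enoate (CNP0168401.1) | C=C([C@@H](CC=C(C)C)OC(C)=O)[C@@H]1C[C@@H]2O[C@]2(C)C(=O)[C@H]1OC(=O)C=C(C)C | target

**Totals**
Total step count: 8. Longest linear sequence: 8 (from 1).

**Three steps most likely to fail**

Step 8 (proposed new step; risks are slow nitrone formation at the hindered ketone and attack of the hydroxylamine on the oxirane). The fallback uses known chemistry and sets out from 13. Enolisation with LiN(SiMe3)2 in THF at −78 °C gives the lithium enolate of 13 F4. This is hydroxylated with 2-(phenylsulfonyl)-3-phenyloxaziridine anti to the C5 substituent and the oxirane to give (1S,3S,4S,6S)-4-[(3R)-3-acetoxy-6-methylhepta-1,5-dien-2-yl]-3-hydroxy-1-methyl-7-oxabicyclo[4.1.0]heptan-2-one F5. Steglich esterification with 3-methylbut-2-enoic acid (DCC, DMAP, CH2Cl2) then comes back to the route at 20.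

Step 1 (moderate yield, competing oxidation at the C5 methine, sensitive enal). The fallback sets out from 1. Ene-type allylic chlorination with Ca(OCl)2 and solid CO2 in CH2Cl2/H2O gives (5R)-5-(3-chloroprop-1-en-2-yl)-2-methylcyclohex-2-en-1-one F1. Oxidation with trimethylamine N-oxide in DMSO (displacement by the N-oxide, then elimination) comes back to the route at 3.

Step 2 (diastereoselectivity at C8 with a hindered alpha-branched enal). The fallback sets out from 3. Unselective Barbier allylation (allyl bromide, Zn, THF/aq. NH4Cl) gives 6 together with its C8 epimer (5R)-5-[(3S)-3-hydroxyhexa-1,5-dien-2-yl]-2-methylcyclohex-2-en-1-one F2. Sharpless kinetic resolution (Ti(OiPr)4, L-(+)-diisopropyl tartrate, 0.6 equiv t-BuOOH, 4 Å MS, CH2Cl2, −20 °C) epoxidises only the fast-reacting 8S epimer, giving (5R)-5-{(2R)-2-[(1S)-1-hydroxybut-3-en-1-yl]oxiran-2-yl}-2-methylcyclohex-2-en-1-one F3, which is removed by chromatography. The unreacted 8R alcohol is 6, where the route is rejoined.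

**Further compounds**
F1 | step 1 | (5R)-5-(3-chloroprop-1-en-2-yl)-2-methylcyclohex-2-en-1-one | C=C(CCl)[C@@H]1CC=C(C)C(=O)C1
F2 | step 2 | (5R)-5-[(3S)-3-hydroxyhexa-1,5-dien-2-yl]-2-methylcyclohex-2-en-1-one | C=C([C@H](CC=C)O)[C@@H]1CC=C(C)C(=O)C1
F3 | step 2 | (5R)-5-{(2R)-2-[(1S)-1-hydroxybut-3-en-1-yl]oxiran-2-yl}-2-methylcyclohex-2-en-1-one | O[C@@H](CC=C)[C@]1(CO1)[C@@H]2CC=C(C)C(=O)C2
F4 | step 8 | lithium enolate of 13 (C1=C6 enolate) | C=C([C@@H](CC=C(C)C)OC(C)=O)[C@@H]1C[C@@H]2O[C@]2(C)C(O[Li])=C1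
F5 | step 8 | (1S,3S,4S,6S)-4-[(3R)-3-acetoxy-6-methylhepta-1,5-dien-2-yl]-3-hydroxy-1-methyl-7-oxabicyclo[4.1.0]heptan-2-one | C=C([C@@H](CC=C(C)C)OC(C)=O)[C@@H]1C[C@@H]2O[C@]2(C)C(=O)[C@H]1O
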